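A percentage point was the unit I had to think in: a repeated reading scattered by 1 percentage point, and the product readings of the earlier runs at 10.0 h spanned 2.4 points.

| flask | starting material | partner | capture agent | protic impurity | remark | time |
|---|---|---|---|---|---|---|
| green | 0.050 M | 0.075 M | 0.050 M | 0.36 mM | run made earlier |  |
| violet | 0.050 M | 0.075 M | 0.050 M | 2.6 mM | run made earlier |  |
| grey | 0.050 M | 0.075 M | 0.086 M | 1 mM | run made earlier |  |
| dusk | 0.050 M | 0.0750 M | 0.0500 M | 1.00 mM |  | 20 h |
| dawn | 0.050 M | 0.0750 M | 0.150 M | 0.250 mM |  | 20 h |
| noon | 0.012 M | 0.0750 M | 0.0800 M | 0.300 mM |  | 20 h |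
| autumn | 0.050 M | 0.0200 M | 0.100 M | 1.00 mM |  | 20 h |
| midnight | 0.050 M | 0.0750 M | 0.100 M | 2.00 mM |  | 20 h |

- green (time / h: product / %, starting material / %): 0.833: 0.1, 67.7; 2.50: 3.8, 37.7; 5.00: 5.7, 26.0; 8.00: 6.8, 17.6; 10.0: 9.9, 15.0
- violet (time / h: product / %, starting material / %): 0.833: 2.1, 64.0; 2.50: 2.6, 37.5; 5.00: 4.5, 25.5; 8.00: 7.5, 15.3; 10.0: 8.2, 13.1
- grey (time / h: product / %, starting material / %): 2.00: 1.5, 47.3; 4.00: 4.6, 28.2; 6.00: 5.6, 19.3; 8.00: 7.7, 17.2; 10.0: 7.5, 14.0

(standard deviation of a reading: 1 percentage point)



* all flasks from highest to lowest amount of product, in percent of the starting material charged, at 20 h (dusk / dawn / noon / autumn / midnight)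
* the amount of product, in percent of the starting material charged of the flask you put first, at 20 h
* the amount of product, in percent of the starting material charged of the flask you put last, at 20 h

I wanted to know what capture agent does to product. I supposed that it takes a share of whatever feeds product, so that with the starting material and partner charges held, product at a given time goes inversely as F, which is one plus βT, with T the capture agent charge. Here βT is a selectivity factor, capture against product. Green and violet held 0.050 M of capture agent, grey 0.086 M, and at 10.0 h product read 9.9%, 8.2% and 7.5%.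

That gave two ways to β. Grey against green gave 16.0 M⁻¹, and grey against violet gave 2.98 M⁻¹. They parted, and impurity was the suspect, at 0.36 mM in green against 2.6 mM in violet. But at 8.00 h green read 6.8% and violet 7.5%, so green's lead had reversed, and I blamed the scatter of a single reading. Pooling green and violet gave 8.05 M⁻¹ for β, the capture strength per molar of capture agent. It is a weak reading, resting on a gap of 1.6 points.

With it, F came to 1.40 in dusk, 1.81 in midnight and 2.21 in dawn. F was lower in dusk than in midnight and lower in midnight than in dawn, so my order ran dusk, midnight, dawn, with dawn at 0.635 of dusk. The straight line through the pooled reading gave an estimate of 18.1% for dusk. At the ends of my order I put noon first, with 6.25 equivalents of partner, and autumn last, with 0.400.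

The forecast was noon > dawn > dusk > midnight > autumn, with 28% at the top and 8% at the bottom, on the ground that “impurity and capture agent hardly matter over these ranges”. My reckoning differs from it on dawn.

The flasks gave noon > dusk > midnight > dawn > autumn, with 20.5% in noon and 3.80% in autumn.

    starting material + partner ⇌ open intermediate (K = 19.0 M⁻¹, k = 0.0450 M⁻¹ min⁻¹)
    open intermediate → product (k = 0.00100 min⁻¹)
    2 starting material → homo dimer (k = 0.0580 M⁻¹ min⁻¹)
    open intermediate + capture agent → trapped intermediate (k = 0.0230 M⁻¹ min⁻¹)
    starting material + protic impurity → quenched substrate (k = 37.0 M⁻¹ min⁻¹)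

Dawn stood at 0.637 of dusk, against the 0.635 from F. The neighbour of noon, charged with 0.020 M of capture agent, keeps noon's starting material and partner, the charges F holds fixed: F was 1.16 there against 1.64 in noon. Scaling noon's 20.5% by that ratio gave 29.1%. That neighbour flask gave 28.8%.

The runs are calculated from invented constants; scatter was added.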